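**Retrosynthetic overview**
- Target ⇒ C16 silyl ether of the enal; the (Z)-enal comes from a C7 tertiary isopropenyl carbinol by a [3,3] chromate shift, and the C3 ester from cis-vaccenic acid.
- The C13–C14 bond is cut by a B-alkyl Suzuki coupling into a ring iodide and an (E)-alkenyl iodide carrying C16.
- Key bond: C11–C12 (quaternary carbon) by Eschenmoser–Claisen [3,3] rearrangement; chirality is relayed carvone C–H → C6 (alkylation) → C9 (Luche) → C11 (Claisen) → C10 (hydroxyl-directed epoxidation).
- Side chain: C16 is bought in methyl (R)-glycidate; both trisubstituted (E)-alkenes come from Negishi carboaluminations.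
- Rings: the only ring, the cyclohexane, is bought as (S)-carvone; no ring is formed.

Assumption: all reagents on the Conditions lines are bought; positions are named with the iridal numbering of the target (C1 = CHO, C3 = ester CH2, C6–C11 = ring, C16 = side-chain carbinol).

**Route**

Step 1
Reactants: 1 (S)-(+)-carvone
Product: 3 (5S,6R)-6-allylcarvone (allyl trans to isopropenyl), via lithium dienolate of carvone 2 (not isolated)
Conditions: LiN(i-Pr)2, THF, −78 °C; allyl bromide, −78 °C → rt
Reagents that add atoms: allyl bromide, C=CCBr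
Why: Kinetic α′-enolate alkylation; the electrophile enters anti to the neighbouring isopropenyl group, which sets C6 from the bought stereocentre.

Step 2
Reactants: 3 (5S,6R)-6-allylcarvone
Product: 4 tertiary allylic alcohol carrying CH2OCH2OMe on the former carbonyl carbon (OH cis to allyl drawn)
Conditions: Bu3SnCH2OCH2OMe, n-BuLi, THF, −78 °C; then 3, −78 °C; H2O
Reagents that add atoms: tributyl[(methoxymethoxy)methyl]stannane, CCCC[Sn](CCCC)(CCCC)COCOC
Why: Tin–lithium exchange gives an α-alkoxymethyllithium (hydroxymethyl anion equivalent) that adds 1,2 to the enone; the new carbinol centre is erased in step 3, so either epimer serves.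

Step 3
Reactants: 4 tertiary allylic alcohol
Product: 5 (4R,5S)-4-allyl-3-[(methoxymethoxy)methyl]-2-methyl-5-isopropenylcyclohex-2-enone
Conditions: [C5H5NH][CrO3Cl], CH2Cl2, 4 Å sieves, rt
Reagents that add atoms: pyridinium chlorochromate, [O-][Cr](=O)(=O)Cl.c1cc[nH+]cc1
Why: Babler–Dauben oxidative transposition ([3,3] shift of the chromate ester, then oxidation) moves the oxygen to C9 and the alkene to C10=C11 without touching C6 or C7.

Step 4
Reactants: 5 transposed enone
Product: 6 allylic alcohol (C9–OH cis to isopropenyl and trans to allyl)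
Conditions: NaBH4, CeCl3·7H2O, MeOH, −78 → 0 °C
Reagents that add atoms: none
Why: Luche 1,2-reduction; as in the carvone to cis-carveol case, hydride arrives anti to the 1,3-related isopropenyl group, which sets C9.

Step 5
Reactants: 6 allylic alcohol
Product: 8 N,N-dimethylacetamide with the new quaternary C11 (CH2CONMe2 cis to isopropenyl and trans to allyl), via ketene N,O-acetal 7 (not isolated)
Conditions: MeC(OMe)2NMe2, xylene, 140 °C
Reagents that add atoms: N,N-dimethylacetamide dimethyl acetal, COC(C)(OC)N(C)C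
Why: Eschenmoser–Claisen rearrangement; the suprafacial [3,3] shift forms C11–C12 on the ring face that carried the C9 oxygen, so the C9 configuration is transferred to the quaternary carbon and the alkene moves to C9=C10.

Step 6
Reactants: 8 MOM-protected amide
Product: 9 hydroxymethyl amide (CH2OH on C11 cis to allyl)
Conditions: ZnBr2, n-PrSH, CH2Cl2, 0 °C
Reagents that add atoms: none
Why: Lewis acid and thiol cleave the methoxymethyl ether under conditions too mild to protonate the trisubstituted alkene or lactonise the amide; no stereocentre is touched.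

Step 7
Reactants: 9 hydroxymethyl amide
Product: 10 epoxy alcohol (C9–C10 epoxide on the CH2OH face)
Conditions: VO(acac)2 (cat.), t-BuOOH, CH2Cl2, 0 °C → rt
Reagents that add atoms: tert-butyl hydroperoxide, CC(C)(C)OO
Why: Hydroxyl-directed vanadium epoxidation; the homoallylic CH2OH delivers oxygen to its own face, which sets the C10–O bond cis to the future C11 methyl and to the allyl arm and leaves the undirected alkenes alone.

Step 8
Reactants: 10 epoxy alcohol
Product: 11 epoxy tosylate
Conditions: TsCl, pyridine, DMAP (cat.), CH2Cl2, 0 °C → rt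
Reagents that add atoms: 4-toluenesulfonyl chloride, Cc1ccc(cc1)S(Cl)(=O)=O
Why: Sulfonylation of the only hydroxyl turns the directing group into a leaving group.

Step 9
Reactants: 11 epoxy tosylate
Product: 12 diol (C10 tertiary OH cis to the C11 methyl and to allyl; CH2CH2OH on C11)
Conditions: LiBHEt3 (excess), THF, 0 → 65 °C; H2O
Reagents that add atoms: none
Why: Hydride reduction does three jobs: SN2 displacement of the neopentyl tosylate (CH2OTs → CH3), epoxide opening at the secondary C9 so that oxygen stays on C10 with retention, and reduction of the tertiary amide to the primary alcohol.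

Step 10
Reactants: 12 diol
Product: 13 triol (C7 tertiary isopropenyl carbinol; OH trans to allyl drawn)
Conditions: SeO2 (0.5 equiv), t-BuOOH, CH2Cl2, rt
Reagents that add atoms: tert-butyl hydroperoxide, CC(C)(C)OO; selenium dioxide, O=[Se]=O
Why: Selenium dioxide allylic oxidation (ene reaction, then [2,3]-sigmatropic shift); on a 1,1-disubstituted alkene the methine hydrogen is taken, as in limonene to p-mentha-1,8-dien-4-ol, and the C7 configuration is irrelevant because C7 becomes sp2 in step 21.

Step 11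
Reactants: 13 triol
Product: 14 primary iodide (C13–I)
Conditions: I2, PPh3, imidazole, CH2Cl2, 0 °C
Reagents that add atoms: iodine, II
Why: Appel-type iodination is selective for the single primary hydroxyl; the two tertiary alcohols do not react at 0 °C.

Step 12
Reactants: 15 6-methylhept-5-en-2-one
Product: 17 6-methylhept-5-en-1-yne, via diethyl enol phosphate 16 (not isolated)
Conditions: LiN(i-Pr)2, THF, −78 °C; ClP(O)(OEt)2; LiN(i-Pr)2 (2.3 equiv), −78 °C → rt; H2O
Reagents that add atoms: none
Why: Negishi methyl ketone to alkyne conversion; the kinetic enol phosphate undergoes base-induced β-elimination.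

Step 13
Reactants: 17 6-methylhept-5-en-1-yne
Product: 19 (E)-1-iodo-2,6-dimethylhepta-1,5-diene, via alkenylalane 18 (not isolated)
Conditions: AlMe3, Cp2ZrCl2 (cat.), CH2Cl2, rt; I2, THF, −30 → 0 °C
Reagents that add atoms: trimethylaluminium, C[Al](C)C; iodine, II
Why: Zirconium-catalysed Negishi carboalumination adds methyl and aluminium syn with methyl on the internal carbon; iodinolysis with retention gives the (E)-iodide.

Step 14
Reactants: 19 (E)-1-iodo-2,6-dimethylhepta-1,5-diene; 20 methyl (R)-glycidate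
Product: 23 methyl (2R,4E)-2-hydroxy-5,9-dimethyldeca-4,8-dienoate, via alkenyllithium 21 (not isolated), via alkenylmagnesium bromide 22 (not isolated)
Conditions: t-BuLi (2.1 equiv), Et2O, −78 °C; MgBr2·OEt2; CuI (10 mol %), 20, THF, −40 → 0 °C; H2O
Reagents that add atoms: none
Why: Copper-catalysed SN2 opening of the glycidic ester at its CH2 carbon by the geometry-retaining alkenyl Grignard reagent; the bought C–O stereocentre is untouched and becomes C16.

Step 15
Reactants: 23 hydroxy ester
Product: 24 methyl (2R,4E)-2-(tert-butyldimethylsilyloxy)-5,9-dimethyldeca-4,8-dienoate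
Conditions: TBSCl, imidazole, DMF, rt
Reagents that add atoms: tert-butyldimethylsilyl chloride, CC(C)(C)[Si](C)(C)Cl
Why: Silylation protects the C16 oxygen until the last step.

Step 16
Reactants: 24 silyloxy ester
Product: 26 (3R,5E)-3-(tert-butyldimethylsilyloxy)-6,10-dimethylundeca-5,9-dien-1-yne, via silyloxy aldehyde 25 (not isolated)
Conditions: i-Bu2AlH, CH2Cl2, −78 °C; MeOH; K2CO3, MeC(O)C(N2)P(O)(OMe)2, 0 °C → rt
Reagents that add atoms: dimethyl (1-diazo-2-oxopropyl)phosphonate, COP(=O)(OC)C(=[N+]=[N-])C(C)=O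
Why: One-pot partial reduction and Seyferth–Gilbert homologation with the Ohira–Bestmann reagent; carbonate at low temperature does not epimerise the α-silyloxy centre.

Step 17
Reactants: 26 silyloxy enyne
Product: 28 (1E,3R,5E)-1-iodo-2,6,10-trimethyl-3-(tert-butyldimethylsilyloxy)undeca-1,5,9-triene, via alkenylalane 27 (not isolated)
Conditions: AlMe3, Cp2ZrCl2 (cat.), CH2Cl2, rt; I2, THF, −30 → 0 °C
Reagents that add atoms: trimethylaluminium, C[Al](C)C; iodine, II
Why: A second Negishi carboalumination and iodinolysis give the (E)-2-methylalkenyl iodide; the adjacent silyloxy centre is not involved.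

Step 18
Reactants: 14 primary iodide; 28 alkenyl iodide
Product: 31 coupled C13–C14 product (C16 silyl ether; C7 and C10 tertiary alcohols free), via dilithio alkoxide alkyllithium 29 (not isolated), via lithium borate 30 (not isolated)
Conditions: 14, t-BuLi (4.2 equiv), Et2O, −78 °C; 9-MeO-9-BBN, THF, −78 °C → rt; 28, Pd(dppf)Cl2 (cat.), AsPh3, Cs2CO3, DMF/H2O, rt
Reagents that add atoms: none
Why: B-alkyl Suzuki–Miyaura coupling; iodine–lithium exchange, trapping as the borate and palladium-catalysed alkyl transfer form C13–C14 with retention of the (E)-alkene and no change at any stereocentre.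

Step 19
Reactants: 31 coupled product
Product: 33 C3 primary alcohol, via B-alkyl-9-BBN adduct 32 (not isolated)
Conditions: 9-BBN, THF, 0 °C → rt; NaOH, H2O2, 0 °C
Reagents that add atoms: hydrogen peroxide, OO
Why: Brown hydroboration–oxidation; 9-BBN selects the monosubstituted allyl alkene over the hindered 1,1-disubstituted and the trisubstituted alkenes and puts boron on the terminal carbon.

Step 20
Reactants: 33 C3 primary alcohol; 34 cis-vaccenic acid
Product: 35 C3 (Z)-octadec-11-enoate
Conditions: EDC·HCl, DMAP (cat.), CH2Cl2, 0 °C → rt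
Reagents that add atoms: none
Why: Steglich-type esterification acylates the only primary hydroxyl; the tertiary alcohols and the silylated C16 oxygen do not react and the cis alkene is not isomerised.

Step 21
Reactants: 35 ester with C7 tertiary isopropenyl carbinol
Product: 36 (2Z)-enal, C16 silyl ether
Conditions: [C5H5NH][CrO3Cl], CH2Cl2, 4 Å sieves, rt
Reagents that add atoms: pyridinium chlorochromate, [O-][Cr](=O)(=O)Cl.c1cc[nH+]cc1
Why: Babler–Dauben oxidative transposition; the tertiary chromate ester shifts [3,3] to the primary chromate, which is oxidised to the enal, and in the chair transition state the in-plane C2 methyl turns away from the substituted C6, so C1 ends syn to C6 (Z).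

Step 22
Reactants: 36 enal silyl ether
Product: 37 target CNP0211807.2
Conditions: HF·pyridine, pyridine, THF, 0 °C → rt
Reagents that add atoms: none
Why: Buffered fluoride desilylation frees the C16 alcohol without touching the enal, the ester or the tertiary alcohol.

**Compound list**
1 | (S)-(+)-carvone, (5S)-2-methyl-5-(prop-1-en-2-yl)cyclohex-2-en-1-one | CC1=CC[C@@H](CC1=O)C(C)=C | starting material
2 | lithium dienolate of carvone (OLi on C1, C1=C6 and C2=C3) | CC1=CC[C@H](C(C)=C)C=C1O[Li] | intermediate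
3 | (5S,6R)-2-methyl-6-(prop-2-en-1-yl)-5-(prop-1-en-2-yl)cyclohex-2-en-1-one; allyl trans to isopropenyl | C=CC[C@@H]1[C@@H](C(C)=C)CC=C(C)C1=O | intermediate
4 | 6-allyl-1-[(methoxymethoxy)methyl]-2-methyl-5-(prop-1-en-2-yl)cyclohex-2-en-1-ol; allyl trans to isopropenyl, OH cis to allyl | C=CC[C@@H]1[C@@H](C(C)=C)CC=C(C)[C@@]1(O)COCOC | intermediate
5 | (4R,5S)-4-allyl-3-[(methoxymethoxy)methyl]-2-methyl-5-(prop-1-en-2-yl)cyclohex-2-en-1-one | C=CC[C@@H]1[C@@H](C(C)=C)CC(=O)C(C)=C1COCOC | intermediate
6 | (1R,4R,5S)-4-allyl-3-[(methoxymethoxy)methyl]-2-methyl-5-(prop-1-en-2-yl)cyclohex-2-en-1-ol; OH cis to isopropenyl | C=CC[C@@H]1[C@@H](C(C)=C)C[C@@H](O)C(C)=C1COCOC | intermediate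
7 | 1-(dimethylamino)vinyl ether of 6 (ketene N,O-acetal) | C=CC[C@@H]1[C@@H](C(C)=C)C[C@@H](OC(=C)N(C)C)C(C)=C1COCOC | intermediate
8 | 2-{6-allyl-1-[(methoxymethoxy)methyl]-2-methyl-5-(prop-1-en-2-yl)cyclohex-2-en-1-yl}-N,N-dimethylacetamide; acetamide arm cis to isopropenyl, trans to allyl | C=CC[C@@H]1[C@@H](C(C)=C)CC=C(C)[C@@]1(COCOC)CC(=O)N(C)C | intermediate
9 | 2-[6-allyl-1-(hydroxymethyl)-2-methyl-5-(prop-1-en-2-yl)cyclohex-2-en-1-yl]-N,N-dimethylacetamide; CH2OH cis to allyl | C=CC[C@@H]1[C@@H](C(C)=C)CC=C(C)[C@@]1(CO)CC(=O)N(C)C | intermediate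
10 | C9–C10 epoxide of 9, oxygen on the face of CH2OH and allyl | C=CC[C@@H]1[C@@H](C(C)=C)C[C@@H]2O[C@]2(C)[C@@]1(CO)CC(=O)N(C)C | intermediate
11 | 4-toluenesulfonate of 10 | C=CC[C@@H]1[C@@H](C(C)=C)C[C@@H]2O[C@]2(C)[C@@]1(COS(=O)(=O)c3ccc(C)cc3)CC(=O)N(C)C | intermediate
12 | 3-allyl-2-(2-hydroxyethyl)-1,2-dimethyl-4-(prop-1-en-2-yl)cyclohexan-1-ol (ring C10, C11, C6, C7); OH cis to the C11 methyl and to allyl, hydroxyethyl cis to isopropenyl | C=CC[C@@H]1[C@@H](C(C)=C)CC[C@](C)(O)[C@@]1(C)CCO | intermediate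
13 | 12 with a tertiary OH on C7 (isopropenyl carbinol; OH trans to allyl) | C=CC[C@@H]1[C@](O)(C(C)=C)CC[C@](C)(O)[C@@]1(C)CCO | intermediate
14 | 13 with C13–OH replaced by iodine | C=CC[C@@H]1[C@](O)(C(C)=C)CC[C@](C)(O)[C@@]1(C)CCI | intermediate
15 | 6-methylhept-5-en-2-one | CC(=O)CCC=C(C)C | starting material
16 | diethyl 6-methylhepta-1,5-dien-2-yl phosphate | C=C(CCC=C(C)C)OP(=O)(OCC)OCC | intermediate
17 | 6-methylhept-5-en-1-yne | C#CCCC=C(C)C | intermediate
18 | (E)-(2,6-dimethylhepta-1,5-dien-1-yl)dimethylalane | C[Al](C)/C=C(\C)CCC=C(C)C | intermediate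
19 | (E)-1-iodo-2,6-dimethylhepta-1,5-diene | I/C=C(\C)CCC=C(C)C | intermediate
20 | methyl (R)-glycidate, methyl (2R)-oxirane-2-carboxylate | COC(=O)[C@H]1CO1 | starting material
21 | (E)-(2,6-dimethylhepta-1,5-dien-1-yl)lithium | [Li]/C=C(\C)CCC=C(C)C | intermediate
22 | (E)-(2,6-dimethylhepta-1,5-dien-1-yl)magnesium bromide | Br[Mg]/C=C(\C)CCC=C(C)C | intermediate
23 | methyl (2R,4E)-2-hydroxy-5,9-dimethyldeca-4,8-dienoate | COC(=O)[C@H](O)C/C=C(\C)CCC=C(C)C | intermediate
24 | methyl (2R,4E)-2-(tert-butyldimethylsilyloxy)-5,9-dimethyldeca-4,8-dienoate | COC(=O)[C@H](O[Si](C)(C)C(C)(C)C)C/C=C(\C)CCC=C(C)C | intermediate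
25 | (2R,4E)-2-(tert-butyldimethylsilyloxy)-5,9-dimethyldeca-4,8-dienal | O=C[C@H](O[Si](C)(C)C(C)(C)C)C/C=C(\C)CCC=C(C)C | intermediate
26 | (3R,5E)-3-(tert-butyldimethylsilyloxy)-6,10-dimethylundeca-5,9-dien-1-yne | C#C[C@H](O[Si](C)(C)C(C)(C)C)C/C=C(\C)CCC=C(C)C | intermediate
27 | dimethylalane from syn methylalumination of 26 (Al on C1, cis to the new methyl) | C[Al](C)/C=C(\C)[C@H](O[Si](C)(C)C(C)(C)C)C/C=C(\C)CCC=C(C)C | intermediate
28 | (1E,3R,5E)-1-iodo-2,6,10-trimethyl-3-(tert-butyldimethylsilyloxy)undeca-1,5,9-triene | I/C=C(\C)[C@H](O[Si](C)(C)C(C)(C)C)C/C=C(\C)CCC=C(C)C | intermediate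
29 | C13-lithio derivative of 14 as its bis(lithium alkoxide) | C=CC[C@@H]1[C@](O[Li])(C(C)=C)CC[C@](C)(O[Li])[C@@]1(C)CC[Li] | intermediate
30 | lithium B-methoxy-B-alkyl-9-borabicyclo[3.3.1]nonane borate from 29 | C=CC[C@@H]1[C@](O[Li])(C(C)=C)CC[C@](C)(O[Li])[C@@]1(C)CC[B-]2(OC)C3CCCC2CCC3.[Li+] | intermediate
31 | coupled product: ring as in 14, C11 arm CH2CH2–CH=C(Me)–CH(OTBS)–CH2–CH=C(Me)–CH2CH2CH=CMe2 (14E,16R,18E) | C=CC[C@@H]1[C@](O)(C(C)=C)CC[C@](C)(O)[C@@]1(C)CC/C=C(\C)[C@H](O[Si](C)(C)C(C)(C)C)C/C=C(\C)CCC=C(C)C | intermediate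
32 | B-(3-substituted propyl)-9-borabicyclo[3.3.1]nonane from 31 (boron on C3) | B1(CCC[C@@H]3[C@](O)(C(C)=C)CC[C@](C)(O)[C@@]3(C)CC/C=C(\C)[C@H](O[Si](C)(C)C(C)(C)C)C/C=C(\C)CCC=C(C)C)C2CCCC1CCC2 | intermediate
33 | 31 with the allyl group converted into CH2CH2CH2OH | OCCC[C@@H]1[C@](O)(C(C)=C)CC[C@](C)(O)[C@@]1(C)CC/C=C(\C)[C@H](O[Si](C)(C)C(C)(C)C)C/C=C(\C)CCC=C(C)C | intermediate
34 | cis-vaccenic acid, (Z)-octadec-11-enoic acid | CCCCCC/C=C\CCCCCCCCCC(=O)O | starting material
35 | (Z)-octadec-11-enoate of 33 at the C3 oxygen | CCCCCC/C=C\CCCCCCCCCC(=O)OCCC[C@@H]1[C@](O)(C(C)=C)CC[C@](C)(O)[C@@]1(C)CC/C=C(\C)[C@H](O[Si](C)(C)C(C)(C)C)C/C=C(\C)CCC=C(C)C | intermediate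
36 | 16-O-tert-butyldimethylsilyl ether of the target, (2Z)-enal | CCCCCC/C=C\CCCCCCCCCC(=O)OCCC[C@@H]1/C(=C(/C)C=O)CC[C@](C)(O)[C@@]1(C)CC/C=C(\C)[C@H](O[Si](C)(C)C(C)(C)C)C/C=C(\C)CCC=C(C)C | intermediate
37 | CNP0211807.2, (2Z,6R,10S,11S,14E,16R,18E)-16-hydroxyiridal 3-O-[(Z)-octadec-11-enoate] | CCCCCC/C=C\CCCCCCCCCC(=O)OCCC[C@@H]1/C(=C(/C)C=O)CC[C@](C)(O)[C@@]1(C)CC/C=C(\C)[C@H](O)C/C=C(\C)CCC=C(C)C | target

**Count**
Total steps: 22. Longest linear sequence: 16 steps (steps 1–11 and 18–22, from (S)-carvone); the side chain takes steps 12–17.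

**Three steps most likely to fail**

Step 10 (tertiary allylic hydroxylation). The fallback sets out from 12 and returns at 13. If the ene/[2,3] sequence attacks the isopropenyl methyl or the allyl arm, the C7–H bond is oxidised by a radical path instead. Kharasch–Sosnovsky acyloxylation (CuBr cat., tert-butyl perbenzoate, PhH, 80 °C) removes the weakest, tertiary allylic hydrogen, and the copper benzoate couples at the more substituted allyl terminus to give the C7 tertiary allylic benzoate of 12 F1. K2CO3 in MeOH then cleaves the benzoate to triol 13.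

Step 18 (alkyl–alkenyl coupling in the presence of two free tertiary alcohols). The fallback sets out from 14 and 28 and returns at 31. If the alkoxide-bearing alkyllithium or its borate fails, no organometallic partner is made. Nickel-catalysed reductive cross-electrophile coupling (NiBr2(dme), 4,4′-di-tert-butyl-2,2′-bipyridine, Zn, NaI, DMA, rt) joins the primary alkyl iodide and the alkenyl iodide directly, tolerates free hydroxyls and keeps the alkene geometry, giving 31 in one operation; new compound: none F0.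

Step 21 (oxidative transposition and Z geometry). The fallback sets out from 35 and returns at 36. If the chromium reagent gives a poor Z:E ratio or degrades the polyene, transposition and oxidation are separated. Ph3SiOReO3 (cat., Et2O, −50 °C) equilibrates the tertiary alcohol with the (2Z)-primary allylic alcohol F2; the (Z)-isomer is separated and the (E)-isomer is put back into the same equilibrium. MnO2 (CH2Cl2, rt) then oxidises F2 to 36.

Further compounds
F1 | step 10 | C7 tertiary allylic benzoate of 12 | C=CC[C@@H]1[C@](OC(=O)c2ccccc2)(C(C)=C)CC[C@](C)(O)[C@@]1(C)CCO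
F0 | step 18 | none | none
F2 | step 21 | (2Z)-primary allylic alcohol isomer of 35 (C7=C2 alkene, C1 CH2OH syn to C6) | CCCCCC/C=C\CCCCCCCCCC(=O)OCCC[C@@H]1/C(=C(/C)CO)CC[C@](C)(O)[C@@]1(C)CC/C=C(\C)[C@H](O[Si](C)(C)C(C)(C)C)C/C=C(\C)CCC=C(C)C
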